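In a closed flask the units of starting material are conserved, so whatever leaves the starting material is booked to some step, and the row asked for is a question of how that booking splits.

| flask | starting material | free catalyst | time |
|---|---|---|---|
| Saturday's | 0.015 M | 0.020 mM | 2.0 h |
| Thursday's | 0.015 M | 0.040 mM | 2.0 h |
| Monday's | 0.015 M | 0.080 mM | 2.0 h |
| Wednesday's | 0.015 M | 0.15 mM | 2.0 h |
| Tuesday's | 0.015 M | 0.30 mM | 2.0 h |

    starting material + target → side product (k1 = 0.0053 M⁻¹ s⁻¹)
    starting material + free catalyst → catalyst intermediate (k2 = 2.1 M⁻¹ s⁻¹)
    catalyst intermediate → free catalyst + target (k3 = 0.071 s⁻¹)
    2 starting material → self-condensation product (k4 = 0.054 M⁻¹ s⁻¹)

- amount of target at the end, in percent of the starting material charged for Saturday's, Thursday's, Monday's, Wednesday's, Tuesday's, in this order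
- the shape of the row from first to last (rises, then falls / falls all the way / falls, then rises / hardly changes / rises all the way)

- percent here means starting material units held: one self-condensation product or side product counts as two
- for a step with 2 of a species take k times the square, and two of it per event
- "hardly changes" means that all values lie within two and a half points (for a concentration: within two and a half percent of the largest)
- run time (Saturday's): 2.0 h

I ask the question backwards: what must the numbers look like for the row not to rise? I reckon with free catalyst held at its charge and with no target lost, so that capture of starting material by free catalyst is pseudo-first-order. Two rates then compete for the starting material: capture, and self-condensation, which goes with the square of [starting material]. Saturday's flask has R = 38.6, where R, the competition ratio, is the rate at which self-condensation uses starting material over the rate at which capture uses it, both at the charge.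

Dividing one rate law by the other and integrating in closed form, I get the target made, as a fraction of the charge, as ln(1 + R(1 − e^(−τ)))/R, where τ is the capture constant times [free catalyst] times the time. At a fixed charge and time, more catalyst lowers R and raises τ, and both lift this fraction.

A flat row needs its values to lie within the margin in the notes, yet this fraction comes to 6.23% in Saturday's flask and 49.2% in Tuesday's. A falling row needs the side step to eat target, but in Saturday's flask the half-life of target by that step, with starting material held at its charge, is 2.4 h, whereas the first half-life of starting material by self-condensation alone is 0.171 h.

So I commit to a rise, from 6.23% in Saturday's flask to 49.2% in Tuesday's. I expect both figures to be high, having left out the catalyst held in the intermediate and the side step.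

The forecast gives 5.2% to 43%, rises all the way, holding that “the target yield climbs almost in step with catalyst loading”, and its top figure lies below mine. The simulation gives 5.14%, 9.80%, 17.8%, 28.6% and 42.9%, so the row rises all the way, below my figures at both ends.

Tuesday's flask still has R = 2.57, above one, so self-condensation outruns capture at its start. Taking that step away lifts Tuesday's target from 42.9% to 87.0%, a gain of 44 percentage points and 77% of what is missing. Saturday's flask has the larger R, yet taking away the loss of starting material to self-condensation product lifts its target from 5.14% to 15.1%, which is 10% of what is missing there, and its τ stands at 0.302.

The constants are those of an exercise; what happens was integrated by code.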